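The chair opened by laying out the two earlier runs and the question about autumn and midnight, which are one charge of substrate read at two times.

| flask | substrate | gas phase | remark | time |
|---|---|---|---|---|
| Monday's | 56 mM | 23 mM (held) | run made earlier |  |
| Wednesday's | 88 mM | 23 mM (held) | run made earlier |  |
| autumn | 40 mM | 23 mM (held) |  | 80 min |
| midnight | 40 mM | 23 mM (held) |  | 160 min |

- Monday's (time / min: substrate / %, target / %): 12.0: 88.1, 10.5; 25.0: 71.9, 29.1; 40.0: 53.2, 47.0; 50.0: 43.4, 57.2
- Wednesday's (time / min: substrate / %, target / %): 6.00: 97.3, 3.2; 15.0: 86.9, 13.4; 30.0: 70.1, 30.5; 50.0: 50.4, 50.5

(scatter of a reading: 0.5 percentage points)

* which of these there is most of at the end, counted by the substrate in it, autumn (target / substrate)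
* which of these there is most of at the end, counted by the substrate in it, midnight (target / substrate)
* final amount of the leader among these, as a percentage of the substrate charged, in autumn
* final amount of the leader among these, as a percentage of the substrate charged, in midnight

The bench chemist reported that substrate and target sum to about 100 percent in both runs, so target is what the peaks show forming. I then proposed one quantity, the clearing time, meaning the minutes in which substrate falls by a factor of e at a given c(substrate). The last stretch of Monday's run reads 49.1 min at a mean c(substrate) of 27.0 mM, while that of Wednesday's run reads 60.6 min at 53.0 mM, so the time is longer at the higher concentration.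

The kineticist argued that if c(dissolved gas) is taken as steady, with gas dissolving at a rate that falls as c(dissolved gas) rises from none and has its ceiling V at none, the clearing time is a constant term plus c(substrate)/V. The two readings give V = 2.26 mM min⁻¹ and a bare clearing time, the pseudo-first-order value as c(substrate) goes to nothing, of 37.1 min, both rough under a scatter of 0.5 percentage points per reading. The chair asked about the start, when no gas is in solution, and Monday's last reading puts the delay at 4.96 min.

I committed to this rule, for the gas phase held as in these flasks: over a stretch, use the clearing time at half the c(substrate) standing at its start. For autumn that time is 46.0 min, from which I reckon 19.6% substrate and 80.4% target. I reckon midnight onward from there at 38.9 min, which gives 2.50% substrate and 97.5% target.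

The forecast gave target as leader in both, at 80% (75% to 85%) for autumn and 97% (88% to 99.5%) for midnight, holding that "The slope is also lower at the higher loading, so the rate saturates in substrate."

The flasks give target as leader in both: autumn holds 81.9% with 18.1% substrate, and midnight holds 98.3% with 1.65% substrate.

    gas phase ⇌ dissolved gas, rate k1*(csat - [dissolved gas]) (kL = 0.00146 s⁻¹)
    substrate + dissolved gas → target (k = 0.0230 L mol⁻¹ s⁻¹)

A neighbouring reading of midnight's flask comes at 90.0 min. From the 18.1% substrate standing in midnight at 80.0 min, the bare clearing time of 37.1 min plus c(substrate)/V at half that concentration gives 38.7 min, so the further 10.0 min should leave 14.0% of the charge. That neighbouring reading holds 14% substrate and 86.3% target.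

The data come from a simulation for an exercise; noise was put on by code.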